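The data are calculated for substances that don't exist; noise was put on by code.

A pitfall with an intermediate is to treat its highest amount like the end yield of a final product, although at that moment making and use of it are equal.

in all of them: catalyst 5 mol%

| charge | substrate | remark | time |
|---|---|---|---|
| east | 0.28 M | run made earlier |  |
| north-west | 0.44 M | run made earlier |  |
| flask | 0.20 M |  | 10 h |

| east: time / h | east: target / % | north-west: time / h | north-west: target / % |
|---|---|---|---|
| 0.133 | 9.5 | 0.133 | 10.9 |
| 0.250 | 11.0 | 0.250 | 11.3 |
| 0.500 | 10.5 | 0.500 | 10.9 |
| 1.33 | 7.9 | 1.33 | 7.2 |
| 2.50 | 4.8 | 2.50 | 4.0 |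
| 6.00 | 1.9 | 6.00 | 1.7 |
| 12.0 | 1.7 | 12.0 | 1.6 |

(standard deviation of a reading: 0.3 percentage points)

- a reading or a percentage of target counts all its forms, free or not

- the moment within 10 h at which there is most target
- the amount of target, in percent of the substrate charged, at that time
- the first time at which target reaches 3.1 %, in the same percent, in min

Minutes of the meeting on the flask. I argued that the front of each curve shows making, the back shows loss, and the top is where the two join, and that this top barely heeded the charge: going from c_substrate 0.28 M in the east run to 0.44 M in the north-west run moved the top reading from 11.0 % to 11.3 %, a step of 0.3 percentage points against a scatter of 0.3 points. My guess was a quasi-steady state: if making of the target scales with the catalyst and c_substrate, and its use with c_substrate and its own amount, then the balance level, in percent of the substrate charged, follows the catalyst loading and not the charge. I therefore proposed to carry the top ratio, the top percentage of target divided by the catalyst loading, read from the two runs as 2.23, which for the flask at 5 mol% gave me 11.2 %.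

The forecaster, working from a “back-extrapolated amplitude above the floor” taken lower as the charge is lower, put the top at 10.5 % (range 9.5 % to 11.3 %) at 0.33 h (range 0.22 h to 0.5 h), with 3.1 % reached after 2.2 min (range 1.3 min to 4.5 min), so we parted on whether the top follows the charge.

The flask gives 10.4 % at 0.453 h, and reaches 3.1 % after 1.82 min.

    substrate + target → side product B (k = 0.0140 L mol⁻¹ s⁻¹)
    crystals ⇌ target, rate k2*(cs2 - [target]) while solid is left; crystals form when [target] > cs2 (solubility = 0.130 M, k = 0.0150 s⁻¹)
    target ⇌ isomer of the product (K = 8.50, k = 1.50 × 10⁻⁴ s⁻¹)
    substrate → side product A (k = 1.50 × 10⁻⁴ s⁻¹)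
    substrate + catalyst → catalyst + target (k = 0.0340 L mol⁻¹ s⁻¹)

In the flask at 0.256 h, dissolved target is made 1.12 times as fast as it is used up. The flask's own top ratio is 2.08, against the carried 2.23. Applied to the same flask with 1.2 mol% of catalyst, the carried ratio gives 2.68 %, and the top of that neighbour flask stands at 2.67 %.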